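The decalin is traced back to an open chain that carries a 1,2,2-trimethylcyclopentane: C10, C1, C2, C3 and C4 form that ring and C5 is an oxirane carbon outside it. In the key step MeAlCl2 opens the oxirane at C5, the gem-dimethyl carbon C4 shifts from C10 to C5 and ring A is thereby enlarged from five to six atoms; the C10 cation then adds to the 8(9)-olefin and closes ring B. The step exploits that C4 flanks C5 and that C10 is quaternary, and it sets C5, C10 and the C6 oxygen at once. The 6-ketone later directs the 7α- and 6β-oxygens.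

Key step: step 8

Remark: labdane numbering is used for all atoms; the cyclopentane stereocentre of 3 (future C10) is carried as a racemate and C6 as both epimers from 11 to 14, because both are erased later (planar C10 cation in step 8, C6 carbonyl in step 9).

Step 1
Reactants: 1 1-(2-methylcyclopent-1-en-1-yl)ethan-1-one
Product: 3 rac-1-(1,2,2-trimethylcyclopentyl)ethan-1-one, via lithium enolate 2 (not isolated)
Conditions: MeLi, CuI, Et2O, 0 °C (gives Me2CuLi); then MeI, DMPU, THF, 0 °C to rt
Reagents that add atoms: lithium dimethylcuprate [Li+].C[Cu-]C; iodomethane CI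
Why: Conjugate addition of the cuprate to the β,β-disubstituted enone creates the gem-dimethyl carbon and the resulting enolate is C-methylated in the same flask (tandem 1,4-addition–enolate alkylation), so the new quaternary stereocentre forms as a racemate, which is acceptable because this carbon becomes the planar C10 cation in step 8.

Step 2
Reactants: 4 nerol [(2Z)-3,7-dimethylocta-2,6-dien-1-ol]
Product: 5 tert-butyl{[(2Z)-3,7-dimethylocta-2,6-dien-1-yl]oxy}diphenylsilane
Conditions: t-BuPh2SiCl, imidazole, DMF, rt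
Reagents that add atoms: tert-butyl(chloro)diphenylsilane CC(C)(C)[Si](Cl)(c1ccccc1)c1ccccc1
Why: Silylation of the primary allylic alcohol with the chlorosilane and imidazole is routine, makes no stereocentre and leaves the Z olefin untouched.

Step 3
Reactants: 5 tert-butyl{[(2Z)-3,7-dimethylocta-2,6-dien-1-yl]oxy}diphenylsilane
Product: 6 (2E,6Z)-8-[(tert-butyldiphenylsilyl)oxy]-2,6-dimethylocta-2,6-dien-1-ol
Conditions: SeO2 (cat.), t-BuOOH, salicylic acid (cat.), CH2Cl2, rt
Reagents that add atoms: tert-butyl hydroperoxide CC(C)(C)OO (terminal oxygen source; SeO2 is the catalytic carrier)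
Why: Allylic oxidation with SeO2 (ene reaction followed by [2,3]-sigmatropic shift) attacks the E methyl group of the terminal trisubstituted olefin, which is more electron-rich than the olefin next to the silyl ether, so the new allylic alcohol should be formed with E geometry and without a stereocentre.

Step 4
Reactants: 6 (2E,6Z)-8-[(tert-butyldiphenylsilyl)oxy]-2,6-dimethylocta-2,6-dien-1-ol
Product: 7 {[(2Z,6E)-8-bromo-3,7-dimethylocta-2,6-dien-1-yl]oxy}(tert-butyl)diphenylsilane
Conditions: CBr4, PPh3, CH2Cl2, 0 °C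
Reagents that add atoms: carbon tetrabromide BrC(Br)(Br)Br
Why: The Appel reaction converts the primary allylic alcohol into the bromide by SN2 displacement of the oxyphosphonium group without allylic transposition or loss of olefin geometry.

Step 5
Reactants: 3 rac-1-(1,2,2-trimethylcyclopentyl)ethan-1-one; 7 {[(2Z,6E)-8-bromo-3,7-dimethylocta-2,6-dien-1-yl]oxy}(tert-butyl)diphenylsilane
Product: 9 (4E,8Z)-10-[(tert-butyldiphenylsilyl)oxy]-4,8-dimethyl-1-(1,2,2-trimethylcyclopentyl)deca-4,8-dien-1-one, via lithium enolate 8 (not isolated)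
Conditions: LiN(iPr)2, THF, −78 °C; then 7, −78 to 0 °C
Reagents that add atoms: none
Why: The methyl ketone can enolise only towards its methyl group, and SN2 alkylation of this lithium enolate by the primary allylic bromide joins the two fragments at the C6–C7 bond without forming a stereocentre.

Step 6
Reactants: 9 (4E,8Z)-10-[(tert-butyldiphenylsilyl)oxy]-4,8-dimethyl-1-(1,2,2-trimethylcyclopentyl)deca-4,8-dien-1-one
Product: 11 (4E,8Z)-2-bromo-10-[(tert-butyldiphenylsilyl)oxy]-4,8-dimethyl-1-(1,2,2-trimethylcyclopentyl)deca-4,8-dien-1-one (both C2 epimers), via trimethylsilyl enol ether 10 (not isolated)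
Conditions: LiN(SiMe3)2, Me3SiCl, THF, −78 °C; then N-bromosuccinimide, −78 to 0 °C
Reagents that add atoms: N-bromosuccinimide O=C1CCC(=O)N1Br
Why: The silyl enol ether, which can form only towards C6, is brominated by N-bromosuccinimide far faster than the trisubstituted olefins (α-halogenation of a ketone through its enol ether); the bromo-bearing carbon forms as both epimers, which is harmless because C6 ends as a carbonyl in step 9.

Step 7
Reactants: 11 (4E,8Z)-2-bromo-10-[(tert-butyldiphenylsilyl)oxy]-4,8-dimethyl-1-(1,2,2-trimethylcyclopentyl)deca-4,8-dien-1-one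
Product: 13 tert-butyl({(2Z,6E)-3,7-dimethyl-8-[(3R)-3-(1,2,2-trimethylcyclopentyl)oxiran-2-yl]octa-2,6-dien-1-yl}oxy)diphenylsilane (both epimers at oxirane C2), via bromohydrin 12 (not isolated)
Conditions: (R)-2-methyl-CBS-oxazaborolidine (0.2 equiv), BH3·SMe2, THF, −20 °C; MeOH; then K2CO3, MeOH, rt
Reagents that add atoms: none
Why: In the CBS reduction the tert-alkyl group acts as the large substituent, so the (R)-oxazaborolidine should deliver hydride to one face of both bromo epimers under catalyst control and set the carbinol as R, and the alkoxide then displaces bromide in a Williamson closure that leaves this centre untouched as C5 of the oxirane.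

Step 8
Reactants: 13 tert-butyl({(2Z,6E)-3,7-dimethyl-8-[(3R)-3-(1,2,2-trimethylcyclopentyl)oxiran-2-yl]octa-2,6-dien-1-yl}oxy)diphenylsilane
Product: 14 (13Z)-15-[(tert-butyldiphenylsilyl)oxy]labda-7,13-dien-6-ol (5S,9S,10R; both C6 epimers)
Conditions: MeAlCl2 (2 equiv), CH2Cl2, −78 °C; then Et3N, MeOH; aq. KNaC4H4O6
Reagents that add atoms: none
Why: Proposed new method: MeAlCl2 activates the oxirane and the C5–O bond breaks with backside participation of the anti-periplanar C10–C4 σ-bond, so the gem-dimethyl carbon C4 shifts from C10 to C5 (Wagner–Meerwein ring enlargement of the cyclopentane to ring A) and leaves a tertiary cation at C10, which the 8(9)-olefin attacks to close ring B before C8 loses a proton towards C7. The closest known reactions are the Lewis acid-induced cyclisations of epoxy olefins, the ring-enlarging ionisation of 1-methylcyclopentylcarbinyl sulfonates and the acid-induced closure of 2,2,6-trimethylcyclohexyl cations onto 1,5-olefins; their merger at a disubstituted oxirane is new. Ring A closes by a suprafacial 1,2-alkyl shift (retention at C4, inversion at C5) and ring B by a 6-endo-trig cation–olefin addition through a chair. C5 is set by inversion of the (R) oxirane carbon, C10 by the chair transition state that places C1 and C4 equatorial on the forming ring (trans fusion, relayed from C5), C9 by the E olefin geometry, and C6 is carried over from the oxirane and erased in step 9. The step needs C4 to migrate in preference to C1, to the methyl group and to a hydride shift from C6: C4 is the most substituted migrating carbon, its shift relieves cyclopentane strain, and the C6–H bond of the intact oxirane cannot align with the breaking C5–O bond. It also needs the cascade to stop after ring B, which the inductively deactivated Z-allylic silyl ether olefin should secure at −78 °C; any 8(9)- or 8(17)-olefin isomer formed alongside converges in step 9.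

Step 9
Reactants: 14 (13Z)-15-[(tert-butyldiphenylsilyl)oxy]labda-7,13-dien-6-ol
Product: 15 (13Z)-15-[(tert-butyldiphenylsilyl)oxy]labda-7,13-dien-6-one (5S,9S,10R)
Conditions: Dess–Martin periodinane, NaHCO3, CH2Cl2, 0 °C to rt; then DBU (0.2 equiv), CH2Cl2, rt
Reagents that add atoms: none
Why: Dess–Martin oxidation converts both C6 epimers into one ketone and DBU moves any 8(9)- or 8(17)-olefin isomer into conjugation (base-mediated isomerisation), while C5 and C9, now epimerisable, settle in the trans-fused arrangement with the side chain equatorial.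

Step 10
Reactants: 15 (13Z)-15-[(tert-butyldiphenylsilyl)oxy]labda-7,13-dien-6-one
Product: 17 (13Z)-15-[(tert-butyldiphenylsilyl)oxy]-7α-hydroxylabda-8,13-dien-6-one, via potassium dienolate 16 (not isolated)
Conditions: KN(SiMe3)2 (0.95 equiv), THF, −78 to 0 °C; then 2-(phenylsulfonyl)-3-phenyloxaziridine, −78 °C; AcOH
Reagents that add atoms: 2-(phenylsulfonyl)-3-phenyloxaziridine O=S(=O)(c1ccccc1)N1OC1c1ccccc1
Why: Under equilibrating conditions the enone should give the more substituted endocyclic dienolate by loss of H-9, and oxygen transfer from the N-sulfonyloxaziridine to its α-carbon (deconjugative α-hydroxylation of an extended enolate) occurs axially on the α face, away from the C10 and 4β methyl groups, to set 7α-OH and leave the 8(9)-olefin in place.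

Step 11
Reactants: 17 (13Z)-15-[(tert-butyldiphenylsilyl)oxy]-7α-hydroxylabda-8,13-dien-6-one
Product: 18 (13Z)-15-[(tert-butyldiphenylsilyl)oxy]labda-8,13-diene-6β,7α-diol
Conditions: Me4NBH(OAc)3, MeCN–AcOH, −30 °C
Reagents that add atoms: none
Why: In this hydroxyl-directed (Evans–Saksena type) reduction the 7α-hydroxyl binds boron and delivers hydride intramolecularly to the α face of the C6 carbonyl, which is also the face free of the two axial methyl groups, so the 6β-alcohol of the trans-diol should result.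

Step 12
Reactants: 18 (13Z)-15-[(tert-butyldiphenylsilyl)oxy]labda-8,13-diene-6β,7α-diol
Product: 19 (13Z)-15-[(tert-butyldiphenylsilyl)oxy]labda-8,13-diene-6β,7α-diyl diacetate
Conditions: Ac2O, DMAP, pyridine, 50 °C
Reagents that add atoms: acetic anhydride CC(=O)OC(C)=O
Why: DMAP-catalysed acylation esterifies the allylic 7α-hydroxyl readily and, on warming, also the hindered axial 6β-hydroxyl, without touching any stereocentre.

Step 13
Reactants: 19 (13Z)-15-[(tert-butyldiphenylsilyl)oxy]labda-8,13-diene-6β,7α-diyl diacetate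
Product: 20 (13Z)-15-hydroxylabda-8,13-diene-6β,7α-diyl diacetate (5S,6S,7S,10S; CNP0187815.3)
Conditions: Bu4NF, AcOH, THF, rt
Reagents that add atoms: none
Why: Fluoride buffered with acetic acid cleaves the primary silyl ether (Si–F bond formation) under conditions in which the two secondary acetates should neither migrate nor hydrolyse, and no stereocentre is affected.

Compound list
1 | 1-(2-methylcyclopent-1-en-1-yl)ethan-1-one | CC(=O)C1=C(C)CCC1 | starting material
2 | lithium 1-(2,2-dimethylcyclopentylidene)ethan-1-olate | [Li]OC(C)=C1CCCC1(C)C | intermediate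
3 | rac-1-(1,2,2-trimethylcyclopentyl)ethan-1-one | CC(=O)C1(C)CCCC1(C)C | intermediate
4 | nerol, (2Z)-3,7-dimethylocta-2,6-dien-1-ol | CC(C)=CCC/C(C)=C\CO | starting material
5 | tert-butyl{[(2Z)-3,7-dimethylocta-2,6-dien-1-yl]oxy}diphenylsilane | CC(C)=CCC/C(C)=C\CO[Si](c1ccccc1)(c1ccccc1)C(C)(C)C | intermediate
6 | (2E,6Z)-8-[(tert-butyldiphenylsilyl)oxy]-2,6-dimethylocta-2,6-dien-1-ol | OC/C(C)=C/CC/C(C)=C\CO[Si](c1ccccc1)(c1ccccc1)C(C)(C)C | intermediate
7 | {[(2Z,6E)-8-bromo-3,7-dimethylocta-2,6-dien-1-yl]oxy}(tert-butyl)diphenylsilane | BrC/C(C)=C/CC/C(C)=C\CO[Si](c1ccccc1)(c1ccccc1)C(C)(C)C | intermediate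
8 | lithium 1-(1,2,2-trimethylcyclopentyl)ethen-1-olate | [Li]OC(=C)C1(C)CCCC1(C)C | intermediate
9 | (4E,8Z)-10-[(tert-butyldiphenylsilyl)oxy]-4,8-dimethyl-1-(1,2,2-trimethylcyclopentyl)deca-4,8-dien-1-one (ring stereocentre racemic) | CC1(C)CCCC1(C)C(=O)CC/C(C)=C/CC/C(C)=C\CO[Si](c2ccccc2)(c3ccccc3)C(C)(C)C | intermediate
10 | trimethylsilyl enol ether of 9 (C1=C2 enol ether; 4E,8Z) | CC1(C)CCCC1(C)C(O[Si](C)(C)C)=CC/C(C)=C/CC/C(C)=C\CO[Si](c2ccccc2)(c3ccccc3)C(C)(C)C | intermediate
11 | (4E,8Z)-2-bromo-10-[(tert-butyldiphenylsilyl)oxy]-4,8-dimethyl-1-(1,2,2-trimethylcyclopentyl)deca-4,8-dien-1-one (both C2 epimers) | CC1(C)CCCC1(C)C(=O)C(Br)C/C(C)=C/CC/C(C)=C\CO[Si](c2ccccc2)(c3ccccc3)C(C)(C)C | intermediate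
12 | (1R,4E,8Z)-2-bromo-10-[(tert-butyldiphenylsilyl)oxy]-4,8-dimethyl-1-(1,2,2-trimethylcyclopentyl)deca-4,8-dien-1-ol (both C2 epimers) | CC1(C)CCCC1(C)[C@@H](O)C(Br)C/C(C)=C/CC/C(C)=C\CO[Si](c2ccccc2)(c3ccccc3)C(C)(C)C | intermediate
13 | tert-butyl({(2Z,6E)-3,7-dimethyl-8-[(3R)-3-(1,2,2-trimethylcyclopentyl)oxiran-2-yl]octa-2,6-dien-1-yl}oxy)diphenylsilane (both epimers at oxirane C2) | CC1(C)CCCC1(C)[C@H]2OC2C/C(C)=C/CC/C(C)=C\CO[Si](c3ccccc3)(c4ccccc4)C(C)(C)C | intermediate
14 | (13Z)-15-[(tert-butyldiphenylsilyl)oxy]labda-7,13-dien-6-ol (5S,9S,10R; both C6 epimers) | OC1C=C(C)[C@H](CC/C(C)=C\CO[Si](c3ccccc3)(c4ccccc4)C(C)(C)C)[C@@]2(C)CCCC(C)(C)[C@H]12 | intermediate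
15 | (13Z)-15-[(tert-butyldiphenylsilyl)oxy]labda-7,13-dien-6-one (5S,9S,10R) | O=C1C=C(C)[C@H](CC/C(C)=C\CO[Si](c3ccccc3)(c4ccccc4)C(C)(C)C)[C@@]2(C)CCCC(C)(C)[C@H]12 | intermediate
16 | potassium (13Z)-15-[(tert-butyldiphenylsilyl)oxy]labda-6,8,13-trien-6-olate | [K]OC1=CC(C)=C(CC/C(C)=C\CO[Si](c3ccccc3)(c4ccccc4)C(C)(C)C)[C@@]2(C)CCCC(C)(C)[C@H]12 | intermediate
17 | (13Z)-15-[(tert-butyldiphenylsilyl)oxy]-7α-hydroxylabda-8,13-dien-6-one (5S,7S,10S) | O=C1[C@@H](O)C(C)=C(CC/C(C)=C\CO[Si](c3ccccc3)(c4ccccc4)C(C)(C)C)[C@@]2(C)CCCC(C)(C)[C@H]12 | intermediate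
18 | (13Z)-15-[(tert-butyldiphenylsilyl)oxy]labda-8,13-diene-6β,7α-diol | O[C@@H]1[C@@H](O)C(C)=C(CC/C(C)=C\CO[Si](c3ccccc3)(c4ccccc4)C(C)(C)C)[C@@]2(C)CCCC(C)(C)[C@H]12 | intermediate
19 | (13Z)-15-[(tert-butyldiphenylsilyl)oxy]labda-8,13-diene-6β,7α-diyl diacetate | CC(=O)O[C@@H]1[C@@H](OC(C)=O)C(C)=C(CC/C(C)=C\CO[Si](c3ccccc3)(c4ccccc4)C(C)(C)C)[C@@]2(C)CCCC(C)(C)[C@H]12 | intermediate
20 | (13Z)-15-hydroxylabda-8,13-diene-6β,7α-diyl diacetate (5S,6S,7S,10S) | CC(=O)O[C@@H]1[C@@H](OC(C)=O)C(C)=C(CC/C(C)=C\CO)[C@@]2(C)CCCC(C)(C)[C@H]12 | target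

Total step count: 13. Longest linear sequence: 12 steps (nerol 4 to target 20, steps 2 to 13).

Steps most likely to fail

Step 8 (proposed new method). The Lewis acid-bound oxirane may isomerise to a ketone by hydride shift before the ring enlargement starts, the C10 cation may lose a proton before ring B closes, or the side-chain olefin may close a third ring. The fallback uses solvolysis chemistry of known type; it sets out from oxirane 13 and returns at alcohol 14. Opening of 13 at the less hindered C6 with 4-methoxyphenol and K2CO3 in DMF at 100 °C should give (1R,4E,8Z)-10-[(tert-butyldiphenylsilyl)oxy]-2-(4-methoxyphenoxy)-4,8-dimethyl-1-(1,2,2-trimethylcyclopentyl)deca-4,8-dien-1-ol F1. MsCl and Et3N should convert its hindered hydroxyl into the neopentyl-type mesylate F2. Buffered solvolysis (2,6-lutidine, (CF3)2CHOH, 50 °C) should ionise F2 with Wagner–Meerwein ring enlargement, and the resulting cyclohexyl cation should close ring B to (13Z)-15-[(tert-butyldiphenylsilyl)oxy]-6-(4-methoxyphenoxy)labda-7,13-diene F3. Oxidative removal of the aryl ether with (NH4)2Ce(NO3)6 in aqueous MeCN then gives 14.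

Step 10. Proton loss from the C8 methyl group instead of C9 would lead to the exocyclic olefin, oxygen transfer could occur at C9 instead of C7, and base could shift the ketol to the conjugated 6-hydroxy-7-ketone. The fallback sets out from enone 15 and returns at ketol 17. Silylation under thermodynamic conditions (Me3SiCl, NaI, Et3N, MeCN) should give (13Z)-15-[(tert-butyldiphenylsilyl)oxy]-6-(trimethylsilyloxy)labda-6,8,13-triene F4. Rubottom oxidation with dimethyldioxirane at −78 °C should epoxidise the enol ether olefin from the α face, and mild acid work-up then gives 17 without a free enolate.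

Step 7. Substrate control by the two racemic α-centres (the bromo carbon and the ring carbon) may compete with the catalyst, which would lower facial selectivity at C5 and with it the enantiomeric purity of everything downstream. The fallback sets out from ketone 9 and returns at oxirane 13 (as one C6 epimer). The potassium enolate of 9 is hydroxylated with the antipode of (camphorsulfonyl)oxaziridine that delivers (2S,4E,8Z)-10-[(tert-butyldiphenylsilyl)oxy]-2-hydroxy-4,8-dimethyl-1-(1,2,2-trimethylcyclopentyl)deca-4,8-dien-1-one F5. Chelation-controlled reduction with Zn(BH4)2 should give the anti (1R,2S)-diol F6, so that C5 is relayed from one oxygen-bearing centre. MsCl (1 equiv, pyridine, −20 °C) should sulfonylate the less hindered C2 hydroxyl to the monomesylate F7, and K2CO3 in MeOH closes the oxirane 13.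

Further compounds
F1 | step 8 | (1R,4E,8Z)-10-[(tert-butyldiphenylsilyl)oxy]-2-(4-methoxyphenoxy)-4,8-dimethyl-1-(1,2,2-trimethylcyclopentyl)deca-4,8-dien-1-ol | CC1(C)CCCC1(C)[C@@H](O)C(Oc2ccc(OC)cc2)C/C(C)=C/CC/C(C)=C\CO[Si](c3ccccc3)(c4ccccc4)C(C)(C)C
F2 | step 8 | (1R,4E,8Z)-10-[(tert-butyldiphenylsilyl)oxy]-2-(4-methoxyphenoxy)-4,8-dimethyl-1-(1,2,2-trimethylcyclopentyl)deca-4,8-dien-1-yl methanesulfonate | CC1(C)CCCC1(C)[C@@H](OS(C)(=O)=O)C(Oc2ccc(OC)cc2)C/C(C)=C/CC/C(C)=C\CO[Si](c3ccccc3)(c4ccccc4)C(C)(C)C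
F3 | step 8 | (13Z)-15-[(tert-butyldiphenylsilyl)oxy]-6-(4-methoxyphenoxy)labda-7,13-diene (5S,9S,10R) | COc1ccc(OC2C=C(C)[C@H](CC/C(C)=C\CO[Si](c3ccccc3)(c4ccccc4)C(C)(C)C)[C@@]5(C)CCCC(C)(C)[C@H]25)cc1
F4 | step 10 | (13Z)-15-[(tert-butyldiphenylsilyl)oxy]-6-(trimethylsilyloxy)labda-6,8,13-triene | C[Si](C)(C)OC1=CC(C)=C(CC/C(C)=C\CO[Si](c3ccccc3)(c4ccccc4)C(C)(C)C)[C@@]2(C)CCCC(C)(C)[C@H]12
F5 | step 7 | (2S,4E,8Z)-10-[(tert-butyldiphenylsilyl)oxy]-2-hydroxy-4,8-dimethyl-1-(1,2,2-trimethylcyclopentyl)deca-4,8-dien-1-one | CC1(C)CCCC1(C)C(=O)[C@@H](O)C/C(C)=C/CC/C(C)=C\CO[Si](c2ccccc2)(c3ccccc3)C(C)(C)C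
F6 | step 7 | (1R,2S,4E,8Z)-10-[(tert-butyldiphenylsilyl)oxy]-4,8-dimethyl-1-(1,2,2-trimethylcyclopentyl)deca-4,8-diene-1,2-diol | CC1(C)CCCC1(C)[C@@H](O)[C@@H](O)C/C(C)=C/CC/C(C)=C\CO[Si](c2ccccc2)(c3ccccc3)C(C)(C)C
F7 | step 7 | (1R,2S,4E,8Z)-10-[(tert-butyldiphenylsilyl)oxy]-1-hydroxy-4,8-dimethyl-1-(1,2,2-trimethylcyclopentyl)deca-4,8-dien-2-yl methanesulfonate | CC1(C)CCCC1(C)[C@@H](O)[C@@H](OS(C)(=O)=O)C/C(C)=C/CC/C(C)=C\CO[Si](c2ccccc2)(c3ccccc3)C(C)(C)C
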